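(Readings and results stem from a simulated flask for substances that don't exist; noise was put on by code.)

3 questions stand on this flask: when target peaks, how high, and when it first reaches the asked level.

| setting | maple | birch | flask |
|---|---|---|---|
| substrate | 0.10 M | 0.15 M | 0.20 M |
| partner | 3 equiv | 3 equiv | 3.00 equiv |
| remark | run made earlier | run made earlier |  |
| time |  |  | 2.0 d |

| run | time / h | target / % | substrate / % |
|---|---|---|---|
| maple | 2.00 | 19 | 32 |
| maple | 4.00 | 33 | 11 |
| maple | 8.00 | 45 | 0 |
| maple | 15.0 | 43 | 0 |
| maple | 30.0 | 36 | 0 |
| birch | 2.00 | 22 | 19 |
| birch | 4.00 | 37 | 4 |
| birch | 8.00 | 44 | 0 |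
| birch | 15.0 | 45 | 1 |
| birch | 30.0 | 37 | 1 |

(scatter of a reading: 1.5 percentage points)

- the best time, 2.0 d at the latest, for target
- the amount of target, in percent of the substrate charged, at that time
- the first time at which target reaches 14%, in the same percent, in d



Two chemists read the maple and birch runs differently. The colleague trusts a clock that runs with c(substrate). At 2.00 h, birch kept less substrate than maple: 19% against 32%. So he scales maple's best reading, at 8.00 h, by the charges, and expects the flask to peak at 4.00 h.

The forecaster freezes something else. From 15.0 h on, substrate reads 0% in maple and 1% in birch, yet target falls in both runs by the last reading. Between the last two readings, maple loses 0.0118 /h and birch 0.0130 /h. The scatter of 1.5 percentage points per reading covers that gap. Pooled, this gives 0.0125 /h, the fade constant: the fraction of target lost per hour after substrate is used, an apparent first-order rate constant. It does not follow the charge, she says.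

Her forecast is 0.33 d, 47.5% and 0.05 d, because “the peak is where intermediate feed equals decay”.

The flask gives 0.362 d, 48.0% and 0.0551 d. Its peak comes later than his time.

    intermediate → decomposed reagent (k = 0.190 /h)
    substrate + target → side product (k = 3.00 /M/h)
    substrate + partner → intermediate + by-product (k = 2.10 /M/h)
    intermediate ⇌ target (K = 9.80, k = 0.320 /h)

His clock belongs to the first hours of the flask: the substrate step reaches its midpoint by 0.565 h. The fade belongs to the flask after its best time. In the flask, target reads 41.0% at 1.00 d, and the fade constant predicts 30.4% at 2.00 d, where it stands at 31.0%. Decomposition of intermediate costs the flask's peak 33 points: without that step it reaches 80.8%. Carried to the same flask read at 8.00 d, the constant turns 31.0% into 5.12%, and that flask holds 5.76%.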